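A direct plan would condense methyl 2,3,4,5-tetramethoxybenzoate A1 with the dianion of 2-hydroxy-4,5-dimethoxyacetophenone A2 (crossed Claisen, C2–C3 bond) to the 1,3-diketone A3. It would then oxidise the phenol ring with PhI(OAc)2 in methanol to the quinone monoketal A4, close the pyranone at O1–C8a through the diketone enol oxygen, aromatise to the 5-hydroxyflavone A5 and methylate. Its weakest steps would be:
(a) the phenol oxidation, because PhI(OAc)2 also attacks the central carbon of an enolised 1,3-diketone and the hydrogen-bonded ortho-acylphenol is deactivated;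
(b) the O1–C8a closure on A4, a ring closure without precedent that would compete with methanol addition and ketal hydrolysis;
(c) the Claisen condensation, slow for an electron-rich, ortho-substituted ester and in need of excess base.

The route would instead disconnect ring A itself, at C4a–C5 and C8–C8a. Ring-A atoms C5, C6, C7 and C8 carry O, H, OMe and O, which is exactly the pattern C=O, CH, C–OMe, C–OH of the cyclobutenol made from methyl semisquarate, while C8a and C4a are C6 and C5 of a preformed 2-aryl-4-pyranone. The key step, a Moore ring expansion of this cyclobutenol, would build the benzene ring onto the pyranone in one thermal operation with every substituent placed by connectivity, so the 5,7,8 versus 5,6,7 question cannot arise. No phenol would be oxidised, no O1–C8a bond would be made on an arene and no acetophenone Claisen condensation would be needed.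

Key step: step 5

Remark: compounds 1, 4 and 9 are taken as commercial; the target is achiral, and the stereocentres of 10, 13 and 15 are racemic and transient.

Step 1
Reactants: 1 1,2,3,4-tetramethoxybenzene
Product: 3 2,3,4,5-tetramethoxybenzoic acid, via (2,3,4,5-tetramethoxyphenyl)lithium 2 (not isolated)
Conditions: n-BuLi (1.1 equiv), TMEDA (1.1 equiv), THF, 0 °C to rt, 2 h; CO2 (dry gas, excess), −78 °C to rt; 1 M HCl
Reagents that add atoms: carbon dioxide, O=C=O
Why: Directed ortho-metalation followed by carboxylation: the two ring C–H positions of 1 are equivalent and each is ortho to a methoxy group, so a single aryllithium should form and be trapped by CO2; no stereocentre is formed.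

Step 2
Reactants: 3 2,3,4,5-tetramethoxybenzoic acid; 4 (E)-4-methoxybut-3-en-2-one
Product: 8 2-(2,3,4,5-tetramethoxyphenyl)-4H-pyran-4-one, via 2,3,4,5-tetramethoxybenzoyl chloride 5 (not isolated), via lithium 4-methoxybuta-1,3-dien-2-olate 6 (not isolated), via enol ether diketone 7 (not isolated)
Conditions: 3, (COCl)2 (1.3 equiv), DMF (cat.), CH2Cl2, 0 °C to rt, evaporate; 4 (2.2 equiv), LiN(SiMe3)2 (2.2 equiv), THF, −78 °C, 30 min, then 5 in THF, −78 °C, 1 h; cold 1 M HCl, extract, evaporate; CF3CO2H (2 equiv), toluene, rt, 12 h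
Reagents that add atoms: none
Why: Claisen-type C-acylation of a kinetic lithium enolate by an acid chloride (the second equivalent of enolate takes up the acidic diketone proton) and acid-catalysed 6-endo addition–elimination of the aryl ketone enol oxygen on the β-methoxy enone with loss of methanol should give the γ-pyrone, the standard synthesis of 2-substituted 4-pyranones from 4-methoxybut-3-en-2-one; no stereocentre is formed.

Step 3
Reactants: 9 dimethyl squarate (3,4-dimethoxycyclobut-3-ene-1,2-dione)
Product: 11 3-methoxycyclobut-3-ene-1,2-dione (methyl semisquarate), via 4-hydroxy-2,3-dimethoxycyclobut-2-en-1-one 10 (not isolated)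
Conditions: LiAlH(OtBu)3 (1.1 equiv), THF, −78 to −20 °C; cold 1 M HCl, extract, evaporate; conc. HCl (cat.), CH2Cl2, rt, 1 h
Reagents that add atoms: water, O
Why: Chemoselective 1,2-reduction of one squarate carbonyl by the hindered hydride, then acid-catalysed ionisation of the allylic hydroxyl, capture of the methoxy-stabilised cation by water and loss of methanol (the established reduction–hydrolysis route from squarate diesters to semisquarate esters) should give 11; the stereocentre of racemic 10 is lost in the second stage.

Step 4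
Reactants: 8 2-(2,3,4,5-tetramethoxyphenyl)-4H-pyran-4-one; 11 3-methoxycyclobut-3-ene-1,2-dione
Product: 13 (±)-4-hydroxy-3-methoxy-4-[4-oxo-6-(2,3,4,5-tetramethoxyphenyl)-4H-pyran-2-yl]cyclobut-2-en-1-one, via 6-lithiopyranone 12 (not isolated)
Conditions: 2,2,6,6-tetramethylpiperidine (1.2 equiv), n-BuLi (1.15 equiv), THF, 0 °C; 8 in THF, −78 °C, 20 min; 11 (1.3 equiv) in THF, −78 °C, 30 min; sat. aq. NH4Cl at −78 °C; crude product passed through Et3N-deactivated silica
Reagents that add atoms: none
Why: Kinetic deprotonation of 8 at C6, the vinylic C–H next to the ring oxygen (the position metalated by hindered amide bases in chromones and β-alkoxy enones), followed by 1,2-addition of the vinyllithium to the C2 ketone of 11, which is more electrophilic than the vinylogous ester carbonyl C1 (the usual regiochemistry of organolithium addition to 3-alkoxycyclobutenediones), should give 13; the carbinol stereocentre forms as a racemate and is destroyed in step 5.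

Step 5
Reactants: 13 (±)-4-hydroxy-3-methoxy-4-[4-oxo-6-(2,3,4,5-tetramethoxyphenyl)-4H-pyran-2-yl]cyclobut-2-en-1-one
Product: 17 5,7,8-trimethoxy-2-(2,3,4,5-tetramethoxyphenyl)-4H-chromen-4-one, via (Z)-dienylketene 14 (not isolated), via 4aH-chromene-4,5-dione 15 (not isolated), via 5,8-dihydroxyflavone 16 (not isolated)
Conditions: degassed toluene (0.02 M), 110 °C, 2 h, Ar; evaporate; K2CO3 (6 equiv), MeI (8 equiv), degassed DMF, 45 °C, 16 h
Reagents that add atoms: iodomethane, CI
Why: Moore rearrangement: conrotatory 4π electrocyclic opening of the C1–C4 bond of 13 should give the (Z)-dienylketene 14, whose ketene carbon closes onto C5 of the pyrone (the nucleophilic β-carbon of its enol ether) by a thermal 6π electrocyclisation to dienone 15, and tautomerisation gives hydroquinone 16, which is methylated in the same flask (Williamson ether synthesis) because it is air-sensitive. The closest known reactions are the hydroquinone- and quinone-forming ring expansions of 4-aryl-, 4-heteroaryl- and 4-alkenyl-4-hydroxycyclobutenones made from squarate esters. Ring A is the only ring closed, by the disrotatory 6π closure that forms C4a–C5 (C8–C8a was made in step 4), while the pyranone and ring B enter intact. The selectivity required is outward rotation of the hydroxyl group in the ring opening, which places the pyranonyl group cis to the ketene and keeps the hydroxyl away from it (no lactonisation); the donor character of OH secures this torquoselectivity. The stereocentre of 13 and the transient C4a centre of 15 are both destroyed on aromatisation, so no stereocontrol is needed. The pattern O-5, H-6, OMe-7, O-8 follows from the atom connectivity of 13 and leaves no regiochemical choice.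

Compound list
1 | 1,2,3,4-tetramethoxybenzene | COc1ccc(OC)c(OC)c1OC | starting material
2 | (2,3,4,5-tetramethoxyphenyl)lithium | [Li]c1cc(OC)c(OC)c(OC)c1OC | intermediate
3 | 2,3,4,5-tetramethoxybenzoic acid | OC(=O)c1cc(OC)c(OC)c(OC)c1OC | intermediate
4 | (E)-4-methoxybut-3-en-2-one | CO/C=C/C(C)=O | starting material
5 | 2,3,4,5-tetramethoxybenzoyl chloride | ClC(=O)c1cc(OC)c(OC)c(OC)c1OC | intermediate
6 | lithium (E)-4-methoxybuta-1,3-dien-2-olate | C=C(O[Li])/C=C/OC | intermediate
7 | (E)-5-methoxy-1-(2,3,4,5-tetramethoxyphenyl)pent-4-ene-1,3-dione (drawn as the diketo form) | CO/C=C/C(=O)CC(=O)c1cc(OC)c(OC)c(OC)c1OC | intermediate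
8 | 2-(2,3,4,5-tetramethoxyphenyl)-4H-pyran-4-one | COc1cc(-c2cc(=O)cco2)c(OC)c(OC)c1OC | intermediate
9 | dimethyl squarate (3,4-dimethoxycyclobut-3-ene-1,2-dione) | COC1=C(OC)C(=O)C1=O | starting material
10 | (±)-4-hydroxy-2,3-dimethoxycyclobut-2-en-1-one | COC1=C(OC)C(O)C1=O | intermediate
11 | 3-methoxycyclobut-3-ene-1,2-dione (methyl semisquarate) | COC1=CC(=O)C1=O | intermediate
12 | [4-oxo-6-(2,3,4,5-tetramethoxyphenyl)-4H-pyran-2-yl]lithium | [Li]c1cc(=O)cc(-c2cc(OC)c(OC)c(OC)c2OC)o1 | intermediate
13 | (±)-4-hydroxy-3-methoxy-4-[4-oxo-6-(2,3,4,5-tetramethoxyphenyl)-4H-pyran-2-yl]cyclobut-2-en-1-one | COC1=CC(=O)C1(O)c1cc(=O)cc(-c2cc(OC)c(OC)c(OC)c2OC)o1 | intermediate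
14 | (3Z)-4-hydroxy-3-methoxy-4-[4-oxo-6-(2,3,4,5-tetramethoxyphenyl)-4H-pyran-2-yl]buta-1,3-dien-1-one (dienylketene) | O=C=C/C(OC)=C(O)\c1cc(=O)cc(-c2cc(OC)c(OC)c(OC)c2OC)o1 | intermediate
15 | (±)-8-hydroxy-7-methoxy-2-(2,3,4,5-tetramethoxyphenyl)-4aH-chromene-4,5-dione | COC1=CC(=O)C2C(=O)C=C(c3cc(OC)c(OC)c(OC)c3OC)OC2=C1O | intermediate
16 | 5,8-dihydroxy-7-methoxy-2-(2,3,4,5-tetramethoxyphenyl)-4H-chromen-4-one | COc1cc(O)c2c(=O)cc(-c3cc(OC)c(OC)c(OC)c3OC)oc2c1O | intermediate
17 | 5,7,8-trimethoxy-2-(2,3,4,5-tetramethoxyphenyl)-4H-chromen-4-one (achiral) | COc1cc(-c2cc(=O)c3c(OC)cc(OC)c(OC)c3o2)c(OC)c(OC)c1OC | target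

Total step count: 5. Longest linear sequence: 4 steps (steps 1, 2, 4 and 5); step 3 is a one-step branch.

Steps most likely to fail

Step 4. The deprotonation of 8 may occur next to the carbonyl (C3 or C5) or on ring B instead of at C6, the lithiated pyrone may add to unreacted 8, and the nucleophile may displace the methoxy group of 11 by conjugate addition–elimination instead of adding to the ketone. Fallback, from 8 back to 13: zincation next to the ring oxygen with TMPZnCl·LiCl (THF, 25 °C), which gives a stable organozinc, and iodination with I2 would give 2-iodo-6-(2,3,4,5-tetramethoxyphenyl)-4H-pyran-4-one F1, whose substitution site can be proven before use. Iodine–magnesium exchange (iPrMgCl·LiCl, THF, −78 °C) would then give chloro[4-oxo-6-(2,3,4,5-tetramethoxyphenyl)-4H-pyran-2-yl]magnesium F2, which would add to 11 at −78 °C and rejoin the route at 13.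

Step 5. The monosubstituted ketene may decay by other paths if the 6π closure onto the cross-conjugated pyrone double bond is slow, the hydroquinone 16 may be oxidised by air before both phenols are methylated, and the hydrogen-bonded 5-OH may be methylated only slowly, so that mixtures result. Fallback, from 16 back to 17: the crude thermolysate would be oxidised on purpose (Ag2O, CH2Cl2, rt) to the stable, chromatographable 7-methoxy-2-(2,3,4,5-tetramethoxyphenyl)-4H-chromene-4,5,8-trione F3. Reductive methylation (aq. Na2S2O4, then Me2SO4 and K2CO3 in acetone at reflux under Ar) would then return to the route at 17.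

Step 2. O-acylation or double acylation of the enolate, self-condensation of the methoxy enone and hydrolysis of the enol ether before ring closure may erode the pyrone synthesis. Fallback, from 3 back to 8: MeLi (2.2 equiv, THF, 0 °C) would convert the acid into 1-(2,3,4,5-tetramethoxyphenyl)ethan-1-one F4. Its lithium enolate (LiN(SiMe3)2, THF, −78 °C) would be acylated by methyl 3,3-dimethoxypropanoate (Claisen condensation) to 5,5-dimethoxy-1-(2,3,4,5-tetramethoxyphenyl)pentane-1,3-dione F5, and CF3CO2H in CH2Cl2 would close F5 with loss of two methanol, rejoining the route at 8.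

Further compounds
F1 | step 4 | 2-iodo-6-(2,3,4,5-tetramethoxyphenyl)-4H-pyran-4-one | COc1cc(-c2cc(=O)cc(I)o2)c(OC)c(OC)c1OC
F2 | step 4 | chloro[4-oxo-6-(2,3,4,5-tetramethoxyphenyl)-4H-pyran-2-yl]magnesium | COc1cc(-c2cc(=O)cc([Mg]Cl)o2)c(OC)c(OC)c1OC
F3 | step 5 | 7-methoxy-2-(2,3,4,5-tetramethoxyphenyl)-4H-chromene-4,5,8-trione | COC1=CC(=O)C2=C(OC(=CC2=O)c3cc(OC)c(OC)c(OC)c3OC)C1=O
F4 | step 2 | 1-(2,3,4,5-tetramethoxyphenyl)ethan-1-one | CC(=O)c1cc(OC)c(OC)c(OC)c1OC
F5 | step 2 | 5,5-dimethoxy-1-(2,3,4,5-tetramethoxyphenyl)pentane-1,3-dione | COC(OC)CC(=O)CC(=O)c1cc(OC)c(OC)c(OC)c1OC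
A1 | direct plan | methyl 2,3,4,5-tetramethoxybenzoate | COC(=O)c1cc(OC)c(OC)c(OC)c1OC
A2 | direct plan | 1-(2-hydroxy-4,5-dimethoxyphenyl)ethan-1-one | CC(=O)c1cc(OC)c(OC)cc1O
A3 | direct plan | 1-(2-hydroxy-4,5-dimethoxyphenyl)-3-(2,3,4,5-tetramethoxyphenyl)propane-1,3-dione | COc1cc(O)c(cc1OC)C(=O)CC(=O)c1cc(OC)c(OC)c(OC)c1OC
A4 | direct plan | 1-(3,3,4-trimethoxy-6-oxocyclohexa-1,4-dien-1-yl)-3-(2,3,4,5-tetramethoxyphenyl)propane-1,3-dione | O=C1C=C(OC)C(OC)(OC)C=C1C(=O)CC(=O)c1cc(OC)c(OC)c(OC)c1OC
A5 | direct plan | 5-hydroxy-7,8-dimethoxy-2-(2,3,4,5-tetramethoxyphenyl)-4H-chromen-4-one | COc1cc(-c2cc(=O)c3c(O)cc(OC)c(OC)c3o2)c(OC)c(OC)c1OC
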